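The quinone ring is numbered C1(=O), C2(N), C3, C4(=O), C4a, C5(CO2H), C6(OH), C7(CH3), C8(OH), C8a. Everything rests on making C1–C8a last in the core: C8a is the only unsubstituted carbon of the benzenoid ring, ortho to O8 and para to O6, and C1/C2 are the carboxyl and α-carbon of an amino acid. An aspartate-type 4-aryl-4-oxo-2-aminobutanoic acid, built on a 3,5-dimethoxy-4-methylphthalic half-ester, is therefore closed by intramolecular Friedel–Crafts acylation; enolisation, air oxidation and N-deprotection follow in the same operation and give the 2-aminoquinone with nitrogen fixed at C2. The dienoic acid, assembled by two anti-Felkin syn aldols across 3-pentanone, is then attached.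

Key step: step 4

Remark on labels: ring atoms are numbered as above; side-chain carbons are C1′ (amide carbonyl) to C17′ (ketal methyl), the ketal carbon being C16′.
Assumption: 3,5-dimethoxy-4-methylbenzoic acid, Boc-3-iodo-L-alanine methyl ester, (4R)-4-benzyl-3-propanoyl-1,3-oxazolidin-2-one, pent-4-enal, pentan-3-one and methyl (2S)-3-hydroxy-2-methylpropanoate are treated as commercial.

**Aromatic core**

Step 1
Reactants: 1 3,5-dimethoxy-4-methylbenzoic acid
Product: 3 3,5-dimethoxy-2-(methoxycarbonyl)-4-methylbenzoic acid, via dilithio benzoate 2 (not isolated)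
Conditions: s-BuLi (2.2 equiv), TMEDA, THF, −78 °C; ClCO2Me (1.0 equiv), −78 °C; aq. HCl
Reagents that add atoms: methyl chloroformate, COC(=O)Cl
Why: Directed ortho-metalation, in which the lithium carboxylate and the adjacent methoxy group cooperate to direct the base to the ring C–H between them (the two such positions are equivalent), followed by C-acylation of the aryllithium, should give the phthalic half-ester whose free acid is the future C4 carbon.

Step 2
Reactants: 3 3,5-dimethoxy-2-(methoxycarbonyl)-4-methylbenzoic acid, 4 methyl (2R)-2-[(tert-butoxycarbonyl)amino]-3-iodopropanoate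
Product: 7 methyl (2S)-2-[(tert-butoxycarbonyl)amino]-4-[3,5-dimethoxy-2-(methoxycarbonyl)-4-methylphenyl]-4-oxobutanoate, via aroyl chloride 5 (not isolated), via alkylzinc iodide 6 (not isolated)
Conditions: 3, (COCl)2, DMF (cat.), CH2Cl2, 0 °C to rt, evaporate; 4, Zn, Me3SiCl (cat.), DMF, rt; then combine, PdCl2(PPh3)2 (5 mol%), THF/DMF, rt
Reagents that add atoms: none
Why: Palladium-catalysed Negishi acylation, in which the serine-derived alkylzinc iodide (stabilised by its carbamate) couples with the aroyl chloride without touching the esters or the α-stereocentre, should put C4, C3, C2 and C1 of the future quinone ring in place.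

Step 3
Reactants: 7 methyl (2S)-2-[(tert-butoxycarbonyl)amino]-4-[3,5-dimethoxy-2-(methoxycarbonyl)-4-methylphenyl]-4-oxobutanoate
Product: 8 (2S)-2-[(tert-butoxycarbonyl)amino]-4-[3,5-dimethoxy-2-(methoxycarbonyl)-4-methylphenyl]-4-oxobutanoic acid
Conditions: LiOH (1.1 equiv), THF/H2O, 0 °C; then aq. HCl to pH 3
Reagents that add atoms: lithium hydroxide, [Li+].[OH-]
Why: Saponification should hydrolyse the unhindered aliphatic ester selectively, because the aryl methyl ester is shielded by two ortho substituents.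

Step 4
Reactants: 8 (2S)-2-[(tert-butoxycarbonyl)amino]-4-[3,5-dimethoxy-2-(methoxycarbonyl)-4-methylphenyl]-4-oxobutanoic acid
Product: 13 methyl 6-amino-2,4-dimethoxy-3-methyl-5,8-dioxo-5,8-dihydronaphthalene-1-carboxylate, via trifluoroacetamido mixed anhydride 9 (not isolated), via ring-closed diketone 10 (not isolated), via trifluoroacetamido hydroquinone 11 (not isolated), via trifluoroacetamido quinone 12 (not isolated)
Conditions: TFA/TFAA, CH2Cl2, 0 °C to rt, evaporate; TfOH (3 equiv), CH2Cl2, 0 °C to rt; then K2CO3, MeOH/H2O, air, rt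
Reagents that add atoms: none
Why: Intramolecular Friedel–Crafts acylation (Haworth-type cyclisation): acid removes the Boc group, the anhydride trifluoroacetylates nitrogen and turns the C1 carboxyl into a mixed anhydride, and triflic acid ionises it so that C8a attacks C1 in a 6-exo-trig closure of the quinone ring. C8a is the only free ring carbon and is activated by the ortho C8 and para C6 methoxy groups, so there is no regiochemical choice, and the C4 ketone, twisted out of plane by its two ortho neighbours, deactivates less than a coplanar acyl group would. The ring-closed 2-amido-2,3-dihydro-1,4-dione should enolise twice to the naphthalene-1,4-diol, which air oxidises in the basic methanolic work-up while the activated trifluoroacetamide is methanolysed. The C2 stereocentre is deliberately lost and no new one is formed. The closest known reactions are the cyclisation of N-trifluoroacetyl amino acid chlorides to 2-amino-1-tetralones and the second acylation of naphthazarin-type syntheses. The step needs acylation to outrun decarbonylation of the α-amido acylium and β-elimination of the amide, which the electron-poor trifluoroacetamide and the doubly activated arene should secure.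

Step 5
Reactants: 13 methyl 6-amino-2,4-dimethoxy-3-methyl-5,8-dioxo-5,8-dihydronaphthalene-1-carboxylate
Product: 14 6-amino-2,4-dihydroxy-3-methyl-5,8-dioxo-5,8-dihydronaphthalene-1-carboxylic acid
Conditions: BBr3 (8 equiv), CH2Cl2, −78 °C to rt; then H2O
Reagents that add atoms: none
Why: Lewis-acid O-demethylation should cleave both aryl methyl ethers, each assisted by chelation to a neighbouring carbonyl, and the methyl ester by the same O–CH3 scission through the ortho-phenoxyboron chelate.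

Step 6
Reactants: 14 6-amino-2,4-dihydroxy-3-methyl-5,8-dioxo-5,8-dihydronaphthalene-1-carboxylic acid
Product: 15 methoxymethyl 6-amino-2,4-bis(methoxymethoxy)-3-methyl-5,8-dioxo-5,8-dihydronaphthalene-1-carboxylate
Conditions: MOMCl (4 equiv), i-Pr2NEt (5 equiv), DMF, 0 °C to rt
Reagents that add atoms: chloromethyl methyl ether, COCCl
Why: O-alkylation should methoxymethylate the carboxylate and both phenoxides, while the vinylogous-amide nitrogen is not nucleophilic without a strong base and stays free.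

**Side chain**

Step 7
Reactants: 16 (4R)-4-benzyl-3-propanoyl-1,3-oxazolidin-2-one, 17 pent-4-enal
Product: 19 (4R)-4-benzyl-3-[(2R,3S)-3-hydroxy-2-methylhept-6-enoyl]-1,3-oxazolidin-2-one, via Z boron enolate 18 (not isolated)
Conditions: n-Bu2BOTf, i-Pr2NEt, CH2Cl2, 0 °C; 17, −78 to 0 °C; then pH 7 buffer, MeOH, H2O2
Reagents that add atoms: none
Why: Evans syn aldol, in which the Z-boron enolate reacts through a Zimmerman–Traxler chair on the face left open by the (R)-benzyl auxiliary, should set C12′ and C13′ syn.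

Step 8
Reactants: 19 (4R)-4-benzyl-3-[(2R,3S)-3-hydroxy-2-methylhept-6-enoyl]-1,3-oxazolidin-2-one
Product: 20 (4R)-4-benzyl-3-[(2R,3S)-2-methyl-3-(triethylsilyloxy)hept-6-enoyl]-1,3-oxazolidin-2-one
Conditions: Et3SiOTf, 2,6-lutidine, CH2Cl2, −78 °C
Reagents that add atoms: triethylsilyl trifluoromethanesulfonate, CC[Si](CC)(CC)OS(=O)(=O)C(F)(F)F
Why: Silylation blocks retro-aldol cleavage and masks O13′ with a group that the dilute acid of the ketal-forming step removes.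

Step 9
Reactants: 20 (4R)-4-benzyl-3-[(2R,3S)-2-methyl-3-(triethylsilyloxy)hept-6-enoyl]-1,3-oxazolidin-2-one
Product: 21 (2S,3S)-2-methyl-3-(triethylsilyloxy)hept-6-en-1-ol
Conditions: LiBH4, H2O (1 equiv), Et2O, 0 °C
Reagents that add atoms: none
Why: Reductive cleavage of the N-acyl oxazolidinone should reduce the exocyclic carbonyl to the primary alcohol and release the auxiliary without touching C12′.

Step 10
Reactants: 21 (2S,3S)-2-methyl-3-(triethylsilyloxy)hept-6-en-1-ol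
Product: 22 (2R,3S)-2-methyl-3-(triethylsilyloxy)hept-6-enal
Conditions: Dess–Martin periodinane, NaHCO3, CH2Cl2, 0 °C to rt
Reagents that add atoms: none
Why: Dess–Martin oxidation under buffered, non-basic conditions should give the α-chiral aldehyde without epimerisation.

Step 11
Reactants: 22 (2R,3S)-2-methyl-3-(triethylsilyloxy)hept-6-enal, 23 pentan-3-one
Product: 25 (4S,5R,6S,7S)-5-hydroxy-4,6-dimethyl-7-(triethylsilyloxy)undec-10-en-3-one, via Z boron enolate 24 (not isolated)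
Conditions: 23, n-Bu2BOTf, i-Pr2NEt, CH2Cl2, −78 to 0 °C; 22, −78 °C; then pH 7 buffer, MeOH, H2O2
Reagents that add atoms: none
Why: Boron-mediated syn aldol, whose chair transition state fixes C10′/C11′ syn and in which a Z-enolate adds to an α-methyl aldehyde in the anti-Felkin sense (the Felkin chair suffers a syn-pentane clash), should give the C11′/C12′ anti relationship.

Step 12
Reactants: 25 (4S,5R,6S,7S)-5-hydroxy-4,6-dimethyl-7-(triethylsilyloxy)undec-10-en-3-one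
Product: 28 (2S)-2-[(1S,3R,4R,5S)-1,4-dimethyl-2,8-dioxabicyclo[3.2.1]octan-3-yl]pentan-3-one, via methyl ketone silyl ether 26 (not isolated), via dihydroxy diketone 27 (not isolated)
Conditions: PdCl2 (10 mol%), CuCl (20 mol%), O2 (1 atm), DMF/H2O (7:1), rt; then aq. HCl (0.5 M), THF, rt
Reagents that add atoms: none
Why: Wacker–Tsuji oxidation of the terminal alkene to the methyl ketone, acid desilylation and intramolecular ketalisation by the C11′/C13′ diol should close the bicyclic ketal under thermodynamic control, the C16′ configuration being dictated by the two carbinol centres.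

Step 13
Reactants: 29 methyl (2S)-3-hydroxy-2-methylpropanoate
Product: 30 methyl (2S)-3-(tert-butyldimethylsilyloxy)-2-methylpropanoate
Conditions: t-BuMe2SiCl, imidazole, CH2Cl2, rt
Reagents that add atoms: tert-butyldimethylsilyl chloride, CC(C)(C)[Si](C)(C)Cl
Why: Silylation protects the primary alcohol that later becomes C5′.

Step 14
Reactants: 30 methyl (2S)-3-(tert-butyldimethylsilyloxy)-2-methylpropanoate
Product: 31 (2S)-3-(tert-butyldimethylsilyloxy)-2-methylpropanal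
Conditions: i-Bu2AlH (1.05 equiv), CH2Cl2, −78 °C; then MeOH, aq. potassium sodium tartrate
Reagents that add atoms: none
Why: Partial ester reduction stops at the aldehyde because the tetrahedral aluminium hemiacetal is stable at −78 °C and collapses only on work-up, so C6′ should not epimerise.

Step 15
Reactants: 28 (2S)-2-[(1S,3R,4R,5S)-1,4-dimethyl-2,8-dioxabicyclo[3.2.1]octan-3-yl]pentan-3-one, 31 (2S)-3-(tert-butyldimethylsilyloxy)-2-methylpropanal
Product: 33 (2S,4R,5S,6S)-7-(tert-butyldimethylsilyloxy)-2-[(1S,3R,4R,5S)-1,4-dimethyl-2,8-dioxabicyclo[3.2.1]octan-3-yl]-5-hydroxy-4,6-dimethylheptan-3-one, via Z tin enolate 32 (not isolated)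
Conditions: Sn(OTf)2, Et3N, CH2Cl2, −78 °C; then 31, −78 °C
Reagents that add atoms: none
Why: Tin-mediated syn aldol of an α-chiral ethyl ketone (divalent tin Z-enolate chelated by the C11′ ring oxygen) should be attacked opposite the C10′ methyl group and add to the aldehyde in the matched anti-Felkin sense, setting C8′ and C7′ in the syn–syn array.

Step 16
Reactants: 33 (2S,4R,5S,6S)-7-(tert-butyldimethylsilyloxy)-2-[(1S,3R,4R,5S)-1,4-dimethyl-2,8-dioxabicyclo[3.2.1]octan-3-yl]-5-hydroxy-4,6-dimethylheptan-3-one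
Product: 34 (2S,3S,4R,5R,6R)-1-(tert-butyldimethylsilyloxy)-6-[(1S,3S,4R,5S)-1,4-dimethyl-2,8-dioxabicyclo[3.2.1]octan-3-yl]-2,4-dimethylheptane-3,5-diol
Conditions: Me4NBH(OAc)3, MeCN/AcOH (1:1), −25 °C
Reagents that add atoms: none
Why: Saksena–Evans reduction, in which the C7′ hydroxyl binds boron and delivers hydride intramolecularly through a chair, should give the 1,3-anti diol and so set C9′.

Step 17
Reactants: 34 (2S,3S,4R,5R,6R)-1-(tert-butyldimethylsilyloxy)-6-[(1S,3S,4R,5S)-1,4-dimethyl-2,8-dioxabicyclo[3.2.1]octan-3-yl]-2,4-dimethylheptane-3,5-diol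
Product: 35 tert-butyl{(2S)-2-[(4S,5R,6R)-6-{(1R)-1-[(1S,3R,4R,5S)-1,4-dimethyl-2,8-dioxabicyclo[3.2.1]octan-3-yl]ethyl}-2,2,5-trimethyl-1,3-dioxan-4-yl]propoxy}dimethylsilane
Conditions: 2,2-dimethoxypropane, PPTS (cat.), CH2Cl2, rt
Reagents that add atoms: 2,2-dimethoxypropane, COC(C)(C)OC
Why: Acetonide formation ties up the C7′/C9′ diol so that the later oxidation and olefinations cannot be diverted into lactol formation or oxa-Michael closure.

Step 18
Reactants: 35 tert-butyl{(2S)-2-[(4S,5R,6R)-6-{(1R)-1-[(1S,3R,4R,5S)-1,4-dimethyl-2,8-dioxabicyclo[3.2.1]octan-3-yl]ethyl}-2,2,5-trimethyl-1,3-dioxan-4-yl]propoxy}dimethylsilane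
Product: 36 (2S)-2-[(4S,5R,6R)-6-{(1R)-1-[(1S,3R,4R,5S)-1,4-dimethyl-2,8-dioxabicyclo[3.2.1]octan-3-yl]ethyl}-2,2,5-trimethyl-1,3-dioxan-4-yl]propan-1-ol
Conditions: Bu4NF, THF, 0 °C to rt
Reagents that add atoms: none
Why: Fluoride-mediated desilylation should free the primary alcohol while the acetonide and the bicyclic ketal are inert.

Step 19
Reactants: 36 (2S)-2-[(4S,5R,6R)-6-{(1R)-1-[(1S,3R,4R,5S)-1,4-dimethyl-2,8-dioxabicyclo[3.2.1]octan-3-yl]ethyl}-2,2,5-trimethyl-1,3-dioxan-4-yl]propan-1-ol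
Product: 37 (2R)-2-[(4R,5S,6S)-6-{(1R)-1-[(1S,3R,4R,5S)-1,4-dimethyl-2,8-dioxabicyclo[3.2.1]octan-3-yl]ethyl}-2,2,5-trimethyl-1,3-dioxan-4-yl]propanal
Conditions: Dess–Martin periodinane, NaHCO3, CH2Cl2, 0 °C to rt
Reagents that add atoms: none
Why: Dess–Martin oxidation should give the C5′ aldehyde without epimerising C6′ (the changed descriptors reflect priorities only).

Step 20
Reactants: 37 (2R)-2-[(4R,5S,6S)-6-{(1R)-1-[(1S,3R,4R,5S)-1,4-dimethyl-2,8-dioxabicyclo[3.2.1]octan-3-yl]ethyl}-2,2,5-trimethyl-1,3-dioxan-4-yl]propanal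
Product: 38 (2E,4S)-4-[(4S,5R,6R)-6-{(1R)-1-[(1S,3R,4R,5S)-1,4-dimethyl-2,8-dioxabicyclo[3.2.1]octan-3-yl]ethyl}-2,2,5-trimethyl-1,3-dioxan-4-yl]pent-2-enal
Conditions: Ph3P=CHCHO, toluene, 80 °C
Reagents that add atoms: (triphenylphosphoranylidene)acetaldehyde, O=CC=P(c1ccccc1)(c1ccccc1)c1ccccc1
Why: Wittig olefination with a formyl-stabilised ylide should give the E-configured C4′=C5′ enal under thermodynamic control of oxaphosphetane formation.

Step 21
Reactants: 38 (2E,4S)-4-[(4S,5R,6R)-6-{(1R)-1-[(1S,3R,4R,5S)-1,4-dimethyl-2,8-dioxabicyclo[3.2.1]octan-3-yl]ethyl}-2,2,5-trimethyl-1,3-dioxan-4-yl]pent-2-enal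
Product: 39 methyl (2Z,4E,6S)-6-[(4S,5R,6R)-6-{(1R)-1-[(1S,3R,4R,5S)-1,4-dimethyl-2,8-dioxabicyclo[3.2.1]octan-3-yl]ethyl}-2,2,5-trimethyl-1,3-dioxan-4-yl]-2-methylhepta-2,4-dienoate
Conditions: (CF3CH2O)2P(O)CH(CH3)CO2Me, KN(SiMe3)2, 18-crown-6, THF, −78 °C
Reagents that add atoms: methyl 2-[bis(2,2,2-trifluoroethoxy)phosphoryl]propanoate, COC(=O)C(C)P(=O)(OCC(F)(F)F)OCC(F)(F)F
Why: Still–Gennari olefination, in which the electron-poor phosphonate makes elimination faster than equilibration, should give the Z-trisubstituted C2′=C3′ bond under kinetic control and leave the E-alkene untouched.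

Step 22
Reactants: 39 methyl (2Z,4E,6S)-6-[(4S,5R,6R)-6-{(1R)-1-[(1S,3R,4R,5S)-1,4-dimethyl-2,8-dioxabicyclo[3.2.1]octan-3-yl]ethyl}-2,2,5-trimethyl-1,3-dioxan-4-yl]-2-methylhepta-2,4-dienoate
Product: 40 (2Z,4E,6S)-6-[(4S,5R,6R)-6-{(1R)-1-[(1S,3R,4R,5S)-1,4-dimethyl-2,8-dioxabicyclo[3.2.1]octan-3-yl]ethyl}-2,2,5-trimethyl-1,3-dioxan-4-yl]-2-methylhepta-2,4-dienoic acid
Conditions: LiOH, THF/MeOH/H2O, rt to 40 °C; then aq. HCl to pH 4, 0 °C
Reagents that add atoms: lithium hydroxide, [Li+].[OH-]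
Why: Saponification should free the dienoic acid, the acetonide and ketal being stable to base and to the brief mild acidification.

**Union and unmasking**

Step 23
Reactants: 15 methoxymethyl 6-amino-2,4-bis(methoxymethoxy)-3-methyl-5,8-dioxo-5,8-dihydronaphthalene-1-carboxylate, 40 (2Z,4E,6S)-6-[(4S,5R,6R)-6-{(1R)-1-[(1S,3R,4R,5S)-1,4-dimethyl-2,8-dioxabicyclo[3.2.1]octan-3-yl]ethyl}-2,2,5-trimethyl-1,3-dioxan-4-yl]-2-methylhepta-2,4-dienoic acid
Product: 43 methoxymethyl 6-{[(2Z,4E,6S)-6-[(4S,5R,6R)-6-{(1R)-1-[(1S,3R,4R,5S)-1,4-dimethyl-2,8-dioxabicyclo[3.2.1]octan-3-yl]ethyl}-2,2,5-trimethyl-1,3-dioxan-4-yl]-2-methylhepta-2,4-dienoyl]amino}-2,4-bis(methoxymethoxy)-3-methyl-5,8-dioxo-5,8-dihydronaphthalene-1-carboxylate, via dienoyl chloride 41 (not isolated), via sodium amide 42 (not isolated)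
Conditions: 40, 1-chloro-N,N,2-trimethylprop-1-en-1-amine, CH2Cl2, 0 °C; 15, NaH (2.2 equiv), THF, 0 °C; then combine, 0 °C to rt
Reagents that add atoms: none
Why: N-acylation of an aminoquinone, in which the neutral chloro-enamine makes the acid chloride without acid or base and the sodium amide of the only acidic site left in 15 attacks it, should give the amide with the Z,E-diene intact.

Step 24
Reactants: 43 methoxymethyl 6-{[(2Z,4E,6S)-6-[(4S,5R,6R)-6-{(1R)-1-[(1S,3R,4R,5S)-1,4-dimethyl-2,8-dioxabicyclo[3.2.1]octan-3-yl]ethyl}-2,2,5-trimethyl-1,3-dioxan-4-yl]-2-methylhepta-2,4-dienoyl]amino}-2,4-bis(methoxymethoxy)-3-methyl-5,8-dioxo-5,8-dihydronaphthalene-1-carboxylate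
Product: 44 rifsaliniketal
Conditions: TFA/H2O/THF (2:1:2), 0 °C to rt
Reagents that add atoms: none
Why: Acid-catalysed acetal hydrolysis should remove the three methoxymethyl groups and the acetonide in one operation, while the bicyclic ketal, the thermodynamic sink of the C11′/C13′ diol and the C16′ ketone, re-closes if it opens.

**Compound list**

1 | 3,5-dimethoxy-4-methylbenzoic acid | COc1cc(C(=O)O)cc(OC)c1C | starting material
2 | lithium 2-lithio-3,5-dimethoxy-4-methylbenzoate | [Li]OC(=O)c1cc(OC)c(C)c(OC)c1[Li] | intermediate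
3 | 3,5-dimethoxy-2-(methoxycarbonyl)-4-methylbenzoic acid | COC(=O)c1c(OC)c(C)c(OC)cc1C(=O)O | intermediate
4 | methyl (2R)-2-[(tert-butoxycarbonyl)amino]-3-iodopropanoate (Boc-3-iodo-L-alanine methyl ester) | CC(C)(C)OC(=O)N[C@@H](CI)C(=O)OC | starting material
5 | 3,5-dimethoxy-2-(methoxycarbonyl)-4-methylbenzoyl chloride | COC(=O)c1c(OC)c(C)c(OC)cc1C(Cl)=O | intermediate
6 | [(2R)-2-[(tert-butoxycarbonyl)amino]-3-methoxy-3-oxopropyl]zinc iodide | CC(C)(C)OC(=O)N[C@@H](C[Zn]I)C(=O)OC | intermediate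
7 | methyl (2S)-2-[(tert-butoxycarbonyl)amino]-4-[3,5-dimethoxy-2-(methoxycarbonyl)-4-methylphenyl]-4-oxobutanoate | COC(=O)c1c(OC)c(C)c(OC)cc1C(=O)C[C@H](NC(=O)OC(C)(C)C)C(=O)OC | intermediate
8 | (2S)-2-[(tert-butoxycarbonyl)amino]-4-[3,5-dimethoxy-2-(methoxycarbonyl)-4-methylphenyl]-4-oxobutanoic acid | COC(=O)c1c(OC)c(C)c(OC)cc1C(=O)C[C@H](NC(=O)OC(C)(C)C)C(=O)O | intermediate
9 | mixed trifluoroacetic anhydride of (2S)-4-[3,5-dimethoxy-2-(methoxycarbonyl)-4-methylphenyl]-4-oxo-2-(trifluoroacetamido)butanoic acid | COC(=O)c1c(OC)c(C)c(OC)cc1C(=O)C[C@H](NC(=O)C(F)(F)F)C(=O)OC(=O)C(F)(F)F | intermediate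
10 | methyl (6S)-2,4-dimethoxy-3-methyl-5,8-dioxo-6-(trifluoroacetamido)-5,6,7,8-tetrahydronaphthalene-1-carboxylate | COC(=O)c1c(OC)c(C)c(OC)c2C(=O)[C@@H](NC(=O)C(F)(F)F)CC(=O)c12 | intermediate
11 | methyl 5,8-dihydroxy-2,4-dimethoxy-3-methyl-6-(trifluoroacetamido)naphthalene-1-carboxylate | COC(=O)c1c(OC)c(C)c(OC)c2c(O)c(NC(=O)C(F)(F)F)cc(O)c12 | intermediate
12 | methyl 2,4-dimethoxy-3-methyl-5,8-dioxo-6-(trifluoroacetamido)-5,8-dihydronaphthalene-1-carboxylate | COC(=O)c1c(OC)c(C)c(OC)c2C(=O)C(NC(=O)C(F)(F)F)=CC(=O)c12 | intermediate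
13 | methyl 6-amino-2,4-dimethoxy-3-methyl-5,8-dioxo-5,8-dihydronaphthalene-1-carboxylate | COC(=O)c1c(OC)c(C)c(OC)c2C(=O)C(N)=CC(=O)c12 | intermediate
14 | 6-amino-2,4-dihydroxy-3-methyl-5,8-dioxo-5,8-dihydronaphthalene-1-carboxylic acid | NC1=CC(=O)c2c(C(=O)O)c(O)c(C)c(O)c2C1=O | intermediate
15 | methoxymethyl 6-amino-2,4-bis(methoxymethoxy)-3-methyl-5,8-dioxo-5,8-dihydronaphthalene-1-carboxylate | COCOC(=O)c1c(OCOC)c(C)c(OCOC)c2C(=O)C(N)=CC(=O)c12 | intermediate
16 | (4R)-4-benzyl-3-propanoyl-1,3-oxazolidin-2-one | CCC(=O)N1[C@H](Cc2ccccc2)COC1=O | starting material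
17 | pent-4-enal | C=CCCC=O | starting material
18 | Z dibutylboron enolate of 16 | C/C=C(/N1[C@H](Cc2ccccc2)COC1=O)OB(CCCC)CCCC | intermediate
19 | (4R)-4-benzyl-3-[(2R,3S)-3-hydroxy-2-methylhept-6-enoyl]-1,3-oxazolidin-2-one | C=CCC[C@H](O)[C@H](C(=O)N1C(=O)OC[C@H]1Cc1ccccc1)C | intermediate
20 | (4R)-4-benzyl-3-[(2R,3S)-2-methyl-3-(triethylsilyloxy)hept-6-enoyl]-1,3-oxazolidin-2-one | C=CCC[C@H](O[Si](CC)(CC)CC)[C@H](C(=O)N1C(=O)OC[C@H]1Cc1ccccc1)C | intermediate
21 | (2S,3S)-2-methyl-3-(triethylsilyloxy)hept-6-en-1-ol | C=CCC[C@H](O[Si](CC)(CC)CC)[C@H](CO)C | intermediate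
22 | (2R,3S)-2-methyl-3-(triethylsilyloxy)hept-6-enal | C=CCC[C@H](O[Si](CC)(CC)CC)[C@H](C=O)C | intermediate
23 | pentan-3-one | CCC(=O)CC | starting material
24 | Z dibutylboron enolate of pentan-3-one | C/C=C(/CC)OB(CCCC)CCCC | intermediate
25 | (4S,5R,6S,7S)-5-hydroxy-4,6-dimethyl-7-(triethylsilyloxy)undec-10-en-3-one | C=CCC[C@H](O[Si](CC)(CC)CC)[C@@H](C)[C@@H](O)[C@H](C)C(=O)CC | intermediate
26 | (5S,6S,7R,8S)-7-hydroxy-6,8-dimethyl-5-(triethylsilyloxy)undecane-2,9-dione | CC(=O)CC[C@H](O[Si](CC)(CC)CC)[C@@H](C)[C@@H](O)[C@H](C)C(=O)CC | intermediate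
27 | (5S,6R,7R,8S)-5,7-dihydroxy-6,8-dimethylundecane-2,9-dione | CC(=O)CC[C@H](O)[C@@H](C)[C@@H](O)[C@H](C)C(=O)CC | intermediate
28 | (2S)-2-[(1S,3R,4R,5S)-1,4-dimethyl-2,8-dioxabicyclo[3.2.1]octan-3-yl]pentan-3-one | CCC(=O)[C@@H](C)[C@@H]1O[C@@]2(C)CC[C@H](O2)[C@H]1C | intermediate
29 | methyl (2S)-3-hydroxy-2-methylpropanoate | OC[C@H](C)C(=O)OC | starting material
30 | methyl (2S)-3-(tert-butyldimethylsilyloxy)-2-methylpropanoate | CC(C)(C)[Si](C)(C)OC[C@H](C)C(=O)OC | intermediate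
31 | (2S)-3-(tert-butyldimethylsilyloxy)-2-methylpropanal | CC(C)(C)[Si](C)(C)OC[C@H](C)C=O | intermediate
32 | Z tin enolate of 28 (divalent tin, one triflate ligand) | C/C=C(\O[Sn]OS(=O)(=O)C(F)(F)F)[C@@H](C)[C@@H]1O[C@@]2(C)CC[C@H](O2)[C@H]1C | intermediate
33 | (2S,4R,5S,6S)-7-(tert-butyldimethylsilyloxy)-2-[(1S,3R,4R,5S)-1,4-dimethyl-2,8-dioxabicyclo[3.2.1]octan-3-yl]-5-hydroxy-4,6-dimethylheptan-3-one | CC(C)(C)[Si](C)(C)OC[C@H](C)[C@H](O)[C@@H](C)C(=O)[C@@H](C)[C@@H]1O[C@@]2(C)CC[C@H](O2)[C@H]1C | intermediate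
34 | (2S,3S,4R,5R,6R)-1-(tert-butyldimethylsilyloxy)-6-[(1S,3S,4R,5S)-1,4-dimethyl-2,8-dioxabicyclo[3.2.1]octan-3-yl]-2,4-dimethylheptane-3,5-diol | CC(C)(C)[Si](C)(C)OC[C@H](C)[C@H](O)[C@@H](C)[C@@H](O)[C@@H](C)[C@@H]1O[C@@]2(C)CC[C@H](O2)[C@H]1C | intermediate
35 | tert-butyl{(2S)-2-[(4S,5R,6R)-6-{(1R)-1-[(1S,3R,4R,5S)-1,4-dimethyl-2,8-dioxabicyclo[3.2.1]octan-3-yl]ethyl}-2,2,5-trimethyl-1,3-dioxan-4-yl]propoxy}dimethylsilane | CC(C)(C)[Si](C)(C)OC[C@H](C)[C@@H]1OC(C)(C)O[C@H]([C@@H]1C)[C@@H](C)[C@@H]2O[C@@]3(C)CC[C@H](O3)[C@H]2C | intermediate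
36 | (2S)-2-[(4S,5R,6R)-6-{(1R)-1-[(1S,3R,4R,5S)-1,4-dimethyl-2,8-dioxabicyclo[3.2.1]octan-3-yl]ethyl}-2,2,5-trimethyl-1,3-dioxan-4-yl]propan-1-ol | OC[C@H](C)[C@@H]1OC(C)(C)O[C@H]([C@@H]1C)[C@@H](C)[C@@H]2O[C@@]3(C)CC[C@H](O3)[C@H]2C | intermediate
37 | (2R)-2-[(4R,5S,6S)-6-{(1R)-1-[(1S,3R,4R,5S)-1,4-dimethyl-2,8-dioxabicyclo[3.2.1]octan-3-yl]ethyl}-2,2,5-trimethyl-1,3-dioxan-4-yl]propanal | O=C[C@H](C)[C@@H]1OC(C)(C)O[C@H]([C@@H]1C)[C@@H](C)[C@@H]2O[C@@]3(C)CC[C@H](O3)[C@H]2C | intermediate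
38 | (2E,4S)-4-[(4S,5R,6R)-6-{(1R)-1-[(1S,3R,4R,5S)-1,4-dimethyl-2,8-dioxabicyclo[3.2.1]octan-3-yl]ethyl}-2,2,5-trimethyl-1,3-dioxan-4-yl]pent-2-enal | O=C/C=C/[C@H](C)[C@@H]1OC(C)(C)O[C@H]([C@@H]1C)[C@@H](C)[C@@H]2O[C@@]3(C)CC[C@H](O3)[C@H]2C | intermediate
39 | methyl (2Z,4E,6S)-6-[(4S,5R,6R)-6-{(1R)-1-[(1S,3R,4R,5S)-1,4-dimethyl-2,8-dioxabicyclo[3.2.1]octan-3-yl]ethyl}-2,2,5-trimethyl-1,3-dioxan-4-yl]-2-methylhepta-2,4-dienoate | C/C(=C/C=C/[C@H](C)[C@@H]1OC(C)(C)O[C@H]([C@@H]1C)[C@@H](C)[C@@H]2O[C@@]3(C)CC[C@H](O3)[C@H]2C)C(=O)OC | intermediate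
40 | (2Z,4E,6S)-6-[(4S,5R,6R)-6-{(1R)-1-[(1S,3R,4R,5S)-1,4-dimethyl-2,8-dioxabicyclo[3.2.1]octan-3-yl]ethyl}-2,2,5-trimethyl-1,3-dioxan-4-yl]-2-methylhepta-2,4-dienoic acid | C/C(=C/C=C/[C@H](C)[C@@H]1OC(C)(C)O[C@H]([C@@H]1C)[C@@H](C)[C@@H]2O[C@@]3(C)CC[C@H](O3)[C@H]2C)C(=O)O | intermediate
41 | acid chloride of 40 | C/C(=C/C=C/[C@H](C)[C@@H]1OC(C)(C)O[C@H]([C@@H]1C)[C@@H](C)[C@@H]2O[C@@]3(C)CC[C@H](O3)[C@H]2C)C(Cl)=O | intermediate
42 | N-sodio derivative of 15 | COCOC(=O)c1c(OCOC)c(C)c(OCOC)c2C(=O)C(N[Na])=CC(=O)c12 | intermediate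
43 | methoxymethyl 6-{[(2Z,4E,6S)-6-[(4S,5R,6R)-6-{(1R)-1-[(1S,3R,4R,5S)-1,4-dimethyl-2,8-dioxabicyclo[3.2.1]octan-3-yl]ethyl}-2,2,5-trimethyl-1,3-dioxan-4-yl]-2-methylhepta-2,4-dienoyl]amino}-2,4-bis(methoxymethoxy)-3-methyl-5,8-dioxo-5,8-dihydronaphthalene-1-carboxylate | C/C(=C/C=C/[C@H](C)[C@@H]1OC(C)(C)O[C@H]([C@@H]1C)[C@@H](C)[C@@H]2O[C@@]3(C)CC[C@H](O3)[C@H]2C)C(=O)NC4=CC(=O)c5c(C(=O)OCOC)c(OCOC)c(C)c(OCOC)c5C4=O | intermediate
44 | rifsaliniketal, (2Z,4E,6S,7S,8R,9R,10R)-N-(5-carboxy-6,8-dihydroxy-7-methyl-1,4-dioxo-1,4-dihydronaphthalen-2-yl)-10-[(1S,3S,4R,5S)-1,4-dimethyl-2,8-dioxabicyclo[3.2.1]octan-3-yl]-7,9-dihydroxy-2,6,8-trimethylundeca-2,4-dienamide | C/C(=C/C=C/[C@H](C)[C@H](O)[C@@H](C)[C@@H](O)[C@@H](C)[C@@H]1O[C@@]2(C)CC[C@H](O2)[C@H]1C)C(=O)NC1=CC(=O)c2c(C(=O)O)c(O)c(C)c(O)c2C1=O | target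

**Totals and risks**

Total step count: 24. Longest linear sequence: 16 steps (steps 7–12 and 15–24, from 16 and 17).

The three steps most likely to fail, in this order:

Step 4. Acylation at C8a, which lies ortho to the C4 ketone, may be slower than loss of carbon monoxide from the α-amido acylium ion or than β-elimination of the amide from the ring-closed diketone. The fallback brings nitrogen in after ring closure. It sets out from 3, converted into 5 as in step 2. Coupling with commercial 3-ethoxy-3-oxopropylzinc bromide under PdCl2(PPh3)2 should give ethyl 4-[3,5-dimethoxy-2-(methoxycarbonyl)-4-methylphenyl]-4-oxobutanoate F1. LiOH should hydrolyse the ethyl ester to 4-[3,5-dimethoxy-2-(methoxycarbonyl)-4-methylphenyl]-4-oxobutanoic acid F2. The nitrogen-free acylium tolerates P2O5/MeSO3H at 60 °C, and cyclisation, enolisation and air oxidation should give methyl 2,4-dimethoxy-3-methyl-5,8-dioxo-5,8-dihydronaphthalene-1-carboxylate F3. NaN3 in aqueous AcOH should then aminate C2, because the C8 methoxy group donates into the C1 carbonyl and leaves the C4 carbonyl, whose β-carbon is C2, as the acceptor. The route is rejoined at 13.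

Step 23. The activated Z,E-dienoyl unit may isomerise to the E,E isomer while the weakly nucleophilic amide anion attacks slowly. The fallback makes the nitrogen an aniline by redox. It sets out from 15 and 40. Na2S2O4 in EtOAc/H2O should reduce the quinone to methoxymethyl 6-amino-5,8-dihydroxy-2,4-bis(methoxymethoxy)-3-methylnaphthalene-1-carboxylate F4. Its amino group should be acylated by 40 under EDC/HOAt without an acid chloride to give the amido-hydroquinone F5. Air or Ag2O should re-oxidise F5, and the route is rejoined at 43.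

Step 11. Facial selectivity may be poor when the achiral enolate adds to the α-methyl aldehyde (Felkin against anti-Felkin). The fallback uses auxiliary control. It sets out from 22. An Evans syn aldol with (4S)-4-benzyl-3-propanoyl-1,3-oxazolidin-2-one (n-Bu2BOTf, i-Pr2NEt) should give (4S)-4-benzyl-3-[(2S,3R,4S,5S)-3-hydroxy-2,4-dimethyl-5-(triethylsilyloxy)non-8-enoyl]-1,3-oxazolidin-2-one F6. AlMe3 with MeNHOMe·HCl should give (2S,3R,4S,5S)-3-hydroxy-N-methoxy-N,2,4-trimethyl-5-(triethylsilyloxy)non-8-enamide F7. EtMgBr should then give the ethyl ketone, and the route is rejoined at 25.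

Further compounds
F1 | step 4 | ethyl 4-[3,5-dimethoxy-2-(methoxycarbonyl)-4-methylphenyl]-4-oxobutanoate | CCOC(=O)CCC(=O)c1cc(OC)c(C)c(OC)c1C(=O)OC
F2 | step 4 | 4-[3,5-dimethoxy-2-(methoxycarbonyl)-4-methylphenyl]-4-oxobutanoic acid | OC(=O)CCC(=O)c1cc(OC)c(C)c(OC)c1C(=O)OC
F3 | step 4 | methyl 2,4-dimethoxy-3-methyl-5,8-dioxo-5,8-dihydronaphthalene-1-carboxylate | COC(=O)c1c(OC)c(C)c(OC)c2C(=O)C=CC(=O)c12
F4 | step 23 | methoxymethyl 6-amino-5,8-dihydroxy-2,4-bis(methoxymethoxy)-3-methylnaphthalene-1-carboxylate | COCOC(=O)c1c(OCOC)c(C)c(OCOC)c2c(O)c(N)cc(O)c12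
F5 | step 23 | methoxymethyl 6-{[(2Z,4E,6S)-6-[(4S,5R,6R)-6-{(1R)-1-[(1S,3R,4R,5S)-1,4-dimethyl-2,8-dioxabicyclo[3.2.1]octan-3-yl]ethyl}-2,2,5-trimethyl-1,3-dioxan-4-yl]-2-methylhepta-2,4-dienoyl]amino}-5,8-dihydroxy-2,4-bis(methoxymethoxy)-3-methylnaphthalene-1-carboxylate | C/C(=C/C=C/[C@H](C)[C@@H]1OC(C)(C)O[C@H]([C@@H]1C)[C@@H](C)[C@@H]2O[C@@]3(C)CC[C@H](O3)[C@H]2C)C(=O)Nc4cc(O)c5c(C(=O)OCOC)c(OCOC)c(C)c(OCOC)c5c4O
F6 | step 11 | (4S)-4-benzyl-3-[(2S,3R,4S,5S)-3-hydroxy-2,4-dimethyl-5-(triethylsilyloxy)non-8-enoyl]-1,3-oxazolidin-2-one | C=CCC[C@H](O[Si](CC)(CC)CC)[C@@H](C)[C@@H](O)[C@H](C)C(=O)N1[C@@H](Cc2ccccc2)COC1=O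
F7 | step 11 | (2S,3R,4S,5S)-3-hydroxy-N-methoxy-N,2,4-trimethyl-5-(triethylsilyloxy)non-8-enamide | C=CCC[C@H](O[Si](CC)(CC)CC)[C@@H](C)[C@@H](O)[C@H](C)C(=O)N(C)OC
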